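**Assumption:** anhydrous ethereal H2O2, both enantiomers of TADDOL and the L-fructose-derived epoxidation ketone are taken as purchasable reagents. Locants C-1 to C-24 in the comments run from the carboxyl carbon to the terminal alkene carbon of the target.

**Retrosynthetic overview**
1. Target acid 24 ⇐ methyl ester 23 (saponification).
2. Both rings of 23 ⇐ acyclic bromo epoxy enoate 20 in one pot: oxolane first (epoxide oxygen displaces C-10 bromide, H2O2 opens the epoxonium ion at C-6), then the 1,2-dioxane (peroxy-Michael addition to the enoate).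
3. 20 ⇐ epoxide 14 + (Z,Z)-chlorodiene 18 (B-alkyl Suzuki); 14 ⇐ triene 13 (Shi epoxidation).
4. 13 ⇐ aldehyde ester 6 + hexenylzinc (asymmetric addition sets C-10), Appel inversion, reduction/Wittig.
5. 6 ⇐ acrolein + acetal Grignard reagent, then Johnson–Claisen rearrangement (E-alkene C-6/C-7).

**Route**

Step 1
Reactants: 1 2-(2-bromoethyl)-1,3-dioxolane; 2 acrolein
Product: 4 1-(1,3-dioxolan-2-yl)pent-4-en-3-ol (racemic), via Grignard reagent 3 (not isolated)
Conditions: Mg, THF, 25–30 °C; then 2, −78 → 0 °C; aq. NH4Cl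
Reagents that add atoms: none
Why: Grignard 1,2-addition to acrolein at low temperature; the carbinol is racemic and its stereocentre is erased in step 2.

Step 2
Reactants: 4 1-(1,3-dioxolan-2-yl)pent-4-en-3-ol
Product: 6 ethyl (4E)-8-oxooct-4-enoate, via acetal ester 5 (not isolated)
Conditions: CH3C(OEt)3 (6 equiv), EtCO2H (cat.), 140 °C, EtOH distilled off; concentrate; then 1 M HCl, THF, rt
Reagents that add atoms: triethyl orthoacetate CCOC(C)(OCC)OCC; water O
Why: Johnson–Claisen rearrangement through a chair transition state with the alkyl group equatorial gives the E-alkene (typically >95:5), and dilute acid then hydrolyses the dioxolane (acetal hydrolysis) without touching the ester.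

Step 3
Reactants: 6 ethyl (4E)-8-oxooct-4-enoate; 7 6-bromohex-1-ene
Product: 10 ethyl (4E,8R)-8-hydroxytetradeca-4,13-dienoate, via hex-5-enylmagnesium bromide 8 (not isolated), via di(hex-5-enyl)zinc 9 (not isolated)
Conditions: 7, Mg, Et2O; ZnCl2 (0.5 equiv per RMgBr), 1,4-dioxane, filter under Ar; (4S,5S)-2,2-dimethyl-α,α,α′,α′-tetraphenyl-1,3-dioxolane-4,5-dimethanol [(S,S)-TADDOL, 0.2 equiv], Ti(OiPr)4 (1.4 equiv), 6, toluene/Et2O, −25 °C; 1 M HCl
Reagents that add atoms: none
Why: Titanium TADDOLate-catalysed enantioselective addition of a salt-free dialkylzinc made from the Grignard reagent (Seebach-type alkylzinc addition); the (S,S)-ligand delivers the alkyl group to the Re face of the aldehyde (the (R,R)-ligand gives Si attack) and sets the (R)-carbinol at C-10, while the ester is inert to R2Zn.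

Step 4
Reactants: 10 ethyl (4E,8R)-8-hydroxytetradeca-4,13-dienoate
Product: 11 ethyl (4E,8S)-8-bromotetradeca-4,13-dienoate
Conditions: CBr4 (1.3 equiv), PPh3 (1.4 equiv), CH2Cl2, −20 → 0 °C
Reagents that add atoms: carbon tetrabromide BrC(Br)(Br)Br
Why: Appel bromination, in which bromide displaces the oxyphosphonium group by SN2 and inverts C-10 to the (S)-bromide.

Step 5
Reactants: 11 ethyl (4E,8S)-8-bromotetradeca-4,13-dienoate
Product: 13 methyl (2E,6E,10S)-10-bromohexadeca-2,6,15-trienoate, via aldehyde 12 (not isolated)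
Conditions: i-Bu2AlH (1.05 equiv), CH2Cl2, −78 °C; then Ph3P=CHCO2Me (1.5 equiv), −78 °C → rt; aq. potassium sodium tartrate (KNaC4H4O6)
Reagents that add atoms: methyl (triphenylphosphoranylidene)acetate COC(=O)C=P(c1ccccc1)(c1ccccc1)c1ccccc1
Why: One-pot half-reduction/Wittig olefination, in which the aluminium hemiacetal formed at −78 °C releases aldehyde 12 to the stabilised ylide on warming to give the E-enoate; the secondary bromide is inert to both reagents.

Step 6
Reactants: 13 methyl (2E,6E,10S)-10-bromohexadeca-2,6,15-trienoate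
Product: 14 methyl (2E)-5-[(2S,3S)-3-[(3S)-3-bromonon-8-en-1-yl]oxiran-2-yl]pent-2-enoate
Conditions: 1,2:4,5-di-O-isopropylidene-β-L-erythro-2,3-hexodiulo-2,6-pyranose (L-fructose-derived ketone, 0.3 equiv), Oxone (2KHSO5·KHSO4·K2SO4, 1.4 equiv), K2CO3, Bu4NHSO4, MeCN/CH2(OMe)2/aq. Na2B4O7 buffer (pH 10.5), 0 °C
Reagents that add atoms: potassium peroxymonosulfate (active component of Oxone) [K+].[O-]S(=O)(=O)OO
Why: Shi asymmetric epoxidation (chiral dioxirane, spiro transition state) picks the electron-rich trans-disubstituted alkene over the enoate and the terminal alkene, and the L-fructose-derived ketone gives the (S,S)-epoxide at C-6/C-7 under reagent control (the D-fructose ketone gives R,R).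

Step 7
Reactants: 15 hex-5-en-1-yne; 16 (Z)-1,2-dichloroethene
Product: 17 (1Z)-1-chloroocta-1,7-dien-3-yne
Conditions: 16 (5 equiv), Pd(PPh3)4 (3 mol%), CuI (6 mol%), n-BuNH2 (2 equiv), Et2O, 20 °C
Reagents that add atoms: none
Why: Sonogashira coupling with excess dichloroethene stops at mono-coupling and retains the Z geometry of the chloroalkene.

Step 8
Reactants: 17 (1Z)-1-chloroocta-1,7-dien-3-yne
Product: 18 (1Z,3Z)-1-chloroocta-1,3,7-triene
Conditions: Zn dust activated with Cu(OAc)2 then AgNO3, MeOH/H2O 1:1, 25–40 °C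
Reagents that add atoms: none
Why: Activated-zinc (Boland-type) reduction adds hydrogen cis to the conjugated triple bond only, giving the Z,Z-chlorodiene and leaving the vinyl chloride and the isolated alkene alone.

Step 9
Reactants: 14 methyl (2E)-5-[(2S,3S)-3-[(3S)-3-bromonon-8-en-1-yl]oxiran-2-yl]pent-2-enoate; 18 (1Z,3Z)-1-chloroocta-1,3,7-triene
Product: 20 methyl (2E)-5-[(2S,3S)-3-[(3S,10Z,12Z)-3-bromoheptadeca-10,12,16-trien-1-yl]oxiran-2-yl]pent-2-enoate, via B-alkyl borane 19 (not isolated)
Conditions: 9-borabicyclo[3.3.1]nonane (9-BBN-H, 1.1 equiv), THF, 0 °C → rt; then 18 (1.3 equiv), Pd(OAc)2 (5 mol%), 2-dicyclohexylphosphino-2′,6′-dimethoxybiphenyl (SPhos, 10 mol%), 3 M aq. K3PO4, THF, 40 °C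
Reagents that add atoms: none
Why: 9-BBN-H hydroborates only the terminal alkene (anti-Markovnikov) and the B-alkyl Suzuki–Miyaura coupling with the alkenyl chloride retains the Z geometry; the epoxide, the enoate and the secondary alkyl bromide (no oxidative addition to zerovalent palladium under these conditions) survive.

Step 10
Reactants: 20 methyl (2E)-5-[(2S,3S)-3-[(3S,10Z,12Z)-3-bromoheptadeca-10,12,16-trien-1-yl]oxiran-2-yl]pent-2-enoate
Product: 23 methyl 2-[(3R,6R)-6-[(2S,5R)-5-[(7Z,9Z)-tetradeca-7,9,13-trien-1-yl]oxolan-2-yl]-1,2-dioxan-3-yl]acetate, via epoxonium triflate 21 (not isolated), via hydroperoxide 22 (not isolated)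
Conditions: AgOTf (AgO3SCF3, 1.3 equiv), anhydrous H2O2 in Et2O (10 equiv), 2,6-di-tert-butyl-4-methylpyridine (1.5 equiv), CH2Cl2/Et2O, −30 → 0 °C, dark; filter; then Et2NH (0.5 equiv), CF3CH2OH, rt
Reagents that add atoms: hydrogen peroxide OO
Why: Proposed new method: AgOTf abstracts bromide with anchimeric assistance by the epoxide oxygen (5-exo, inversion at C-10) to give epoxonium ion 21, H2O2 opens it at the exocyclic carbon C-6 with inversion to give trans-oxolane hydroperoxide 22 (C-7 retained), and amine-catalysed reversible 6-exo peroxy-Michael addition through a chair with both substituents equatorial closes the trans-3,6-disubstituted 1,2-dioxane and sets C-3; the closest known reactions are silver-promoted epoxonium formation from bromo epoxides with capture by water, silver-assisted perhydrolysis of alkyl halides, and intramolecular hydroperoxide conjugate addition to enoates.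

Step 11
Reactants: 23 methyl 2-[(3R,6R)-6-[(2S,5R)-5-[(7Z,9Z)-tetradeca-7,9,13-trien-1-yl]oxolan-2-yl]-1,2-dioxan-3-yl]acetate
Product: 24 2-[(3R,6R)-6-[(2S,5R)-5-[(7Z,9Z)-tetradeca-7,9,13-trien-1-yl]oxolan-2-yl]-1,2-dioxan-3-yl]acetic acid (target)
Conditions: LiOH (3 equiv), THF/H2O 3:1, 0 °C → rt; 1 M HCl to pH 3
Reagents that add atoms: lithium hydroxide [Li+].[OH-]
Why: Mild ester saponification; the dialkyl peroxide, the oxolane and the alkenes tolerate cold aqueous hydroxide, and C-3 already sits in its thermodynamically preferred trans position so no stereocentre is lost.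

**Compound list**
1 | 2-(2-bromoethyl)-1,3-dioxolane | BrCCC1OCCO1 | starting material
2 | acrolein (prop-2-enal) | C=CC=O | starting material
3 | [2-(1,3-dioxolan-2-yl)ethyl]magnesium bromide | Br[Mg]CCC1OCCO1 | intermediate (not isolated)
4 | 1-(1,3-dioxolan-2-yl)pent-4-en-3-ol, racemic | C=CC(O)CCC1OCCO1 | intermediate
5 | ethyl (4E)-7-(1,3-dioxolan-2-yl)hept-4-enoate | CCOC(=O)CC/C=C/CCC1OCCO1 | intermediate (not isolated)
6 | ethyl (4E)-8-oxooct-4-enoate | CCOC(=O)CC/C=C/CCC=O | intermediate
7 | 6-bromohex-1-ene | BrCCCCC=C | starting material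
8 | hex-5-enylmagnesium bromide | C=CCCCC[Mg]Br | intermediate (not isolated)
9 | di(hex-5-enyl)zinc | C=CCCCC[Zn]CCCCC=C | intermediate (not isolated)
10 | ethyl (4E,8R)-8-hydroxytetradeca-4,13-dienoate | CCOC(=O)CC/C=C/CC[C@H](O)CCCCC=C | intermediate
11 | ethyl (4E,8S)-8-bromotetradeca-4,13-dienoate | CCOC(=O)CC/C=C/CC[C@@H](Br)CCCCC=C | intermediate
12 | (4E,8S)-8-bromotetradeca-4,13-dienal | O=CCC/C=C/CC[C@@H](Br)CCCCC=C | intermediate (not isolated)
13 | methyl (2E,6E,10S)-10-bromohexadeca-2,6,15-trienoate | COC(=O)/C=C/CC/C=C/CC[C@@H](Br)CCCCC=C | intermediate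
14 | methyl (2E)-5-[(2S,3S)-3-[(3S)-3-bromonon-8-en-1-yl]oxiran-2-yl]pent-2-enoate | COC(=O)/C=C/CC[C@@H]1O[C@H]1CC[C@@H](Br)CCCCC=C | intermediate
15 | hex-5-en-1-yne | C#CCCC=C | starting material
16 | (Z)-1,2-dichloroethene | Cl/C=C\Cl | starting material
17 | (1Z)-1-chloroocta-1,7-dien-3-yne | Cl/C=C\C#CCCC=C | intermediate
18 | (1Z,3Z)-1-chloroocta-1,3,7-triene | Cl/C=C\C=C/CCC=C | intermediate
19 | methyl (2E)-5-[(2S,3S)-3-[(3S)-9-(9-borabicyclo[3.3.1]nonan-9-yl)-3-bromononyl]oxiran-2-yl]pent-2-enoate | COC(=O)/C=C/CC[C@@H]1O[C@H]1CC[C@@H](Br)CCCCCCB2C3CCCC2CCC3 | intermediate (not isolated)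
20 | methyl (2E)-5-[(2S,3S)-3-[(3S,10Z,12Z)-3-bromoheptadeca-10,12,16-trien-1-yl]oxiran-2-yl]pent-2-enoate | COC(=O)/C=C/CC[C@@H]1O[C@H]1CC[C@@H](Br)CCCCCC/C=C\C=C/CCC=C | intermediate
21 | 1-oxoniabicyclo[3.1.0]hexane triflate from 20: O+ bonded to C-6, C-7 and C-10 (C-6 S, C-7 S, C-10 R), carrying the C-11 to C-24 trienyl chain on C-10 and the (3E)-5-methoxy-5-oxopent-3-enyl chain on C-6 | C=CCC/C=C\C=C/CCCCCC[C@@H]1CC[C@H]2[C@H](CC/C=C/C(=O)OC)[O+]12.[O-]S(=O)(=O)C(F)(F)F | intermediate (not isolated)
22 | methyl (2E,6R)-6-hydroperoxy-6-[(2S,5R)-5-[(7Z,9Z)-tetradeca-7,9,13-trien-1-yl]oxolan-2-yl]hex-2-enoate | C=CCC/C=C\C=C/CCCCCC[C@@H]1CC[C@@H]([C@H](OO)CC/C=C/C(=O)OC)O1 | intermediate (not isolated)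
23 | methyl 2-[(3R,6R)-6-[(2S,5R)-5-[(7Z,9Z)-tetradeca-7,9,13-trien-1-yl]oxolan-2-yl]-1,2-dioxan-3-yl]acetate | C=CCC/C=C\C=C/CCCCCC[C@@H]1CC[C@@H]([C@H]2CC[C@H](CC(=O)OC)OO2)O1 | intermediate
24 | 2-[(3R,6R)-6-[(2S,5R)-5-[(7Z,9Z)-tetradeca-7,9,13-trien-1-yl]oxolan-2-yl]-1,2-dioxan-3-yl]acetic acid | C=CCC/C=C\C=C/CCCCCC[C@@H]1CC[C@@H]([C@H]2CC[C@H](CC(=O)O)OO2)O1 | target

**Totals**
Total step count: 11. Longest linear sequence: 9 (steps 1–6, 9–11); the chlorodiene branch is 2 steps (7–8).

**Three steps most likely to fail, with fallbacks**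

Step 10 (silver-triggered double ring closure). The risks are attack of H2O2 at the ring-fusion carbon C-7 of the epoxonium ion (ring expansion to an oxane), direct silver-assisted perhydrolysis at C-10, and incomplete trans selectivity at C-3. The fallback sets out from 20 and returns to the route at 23; it drops the epoxonium trigger for acid-catalysed perhydrolysis followed by base-mediated closure of both rings. Compound 20 is treated with anhydrous H2O2 in Et2O and H3PMo12O40 (2 mol%). The epoxide is opened with inversion at the attacked carbon but without regiocontrol, giving methyl (2E,6R,7S,10S,17Z,19Z)-10-bromo-6-hydroperoxy-7-hydroxytetracosa-2,17,19,23-tetraenoate F1 together with the regioisomer methyl (2E,6S,7R,10S,17Z,19Z)-10-bromo-7-hydroperoxy-6-hydroxytetracosa-2,17,19,23-tetraenoate F2, which is removed by chromatography. F1 with K2CO3 in MeOH at rt undergoes the peroxy-Michael closure of the dioxane and Williamson closure of the oxolane (the C-7 alkoxide displaces the C-10 bromide with inversion) to give 23. At most half of the material is used.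

Step 9 (B-alkyl Suzuki coupling with an unactivated alkenyl chloride beside an epoxide and a secondary bromide). The fallback sets out from 14 and returns at 20; it moves the cis-reduction onto the main line so that a more reactive electrophile can be used. Borane 19, made from 14 as before, is coupled with chloroenyne 17 (PdCl2(dppf), K3PO4, THF/DMF/H2O, rt) to give methyl (2E)-5-[(2S,3S)-3-[(3S,10Z)-3-bromoheptadeca-10,16-dien-12-yn-1-yl]oxiran-2-yl]pent-2-enoate F3. The conjugated triple bond of F3 is then reduced with Zn dust activated by Cu(OAc)2 and AgNO3 in MeOH/H2O to give 20.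

Step 4 (Appel bromination; partial loss of configuration or elimination at C-10 would carry through to the oxolane). The fallback sets out from 10 and returns at 11; it separates activation from displacement. Alcohol 10 is converted with MsCl/Et3N (CH2Cl2, 0 °C, retention) into ethyl (4E,8R)-8-(methanesulfonyloxy)tetradeca-4,13-dienoate F4. F4 is then displaced with LiBr in acetone at 40 °C in a clean SN2 reaction with inversion to give 11.

**Further compounds**
F1 | step 10 | methyl (2E,6R,7S,10S,17Z,19Z)-10-bromo-6-hydroperoxy-7-hydroxytetracosa-2,17,19,23-tetraenoate | C=CCC/C=C\C=C/CCCCCC[C@H](Br)CC[C@H](O)[C@H](OO)CC/C=C/C(=O)OC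
F2 | step 10 | methyl (2E,6S,7R,10S,17Z,19Z)-10-bromo-7-hydroperoxy-6-hydroxytetracosa-2,17,19,23-tetraenoate | C=CCC/C=C\C=C/CCCCCC[C@H](Br)CC[C@@H](OO)[C@@H](O)CC/C=C/C(=O)OC
F3 | step 9 | methyl (2E)-5-[(2S,3S)-3-[(3S,10Z)-3-bromoheptadeca-10,16-dien-12-yn-1-yl]oxiran-2-yl]pent-2-enoate | COC(=O)/C=C/CC[C@@H]1O[C@H]1CC[C@@H](Br)CCCCCC/C=C\C#CCCC=C
F4 | step 4 | ethyl (4E,8R)-8-(methanesulfonyloxy)tetradeca-4,13-dienoate | CCOC(=O)CC/C=C/CC[C@H](OS(C)(=O)=O)CCCCC=C
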